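Everything rests on cutting the O1–C8a bond of ring C. The array O1–C8a=C4a–C4, flanked by quaternary C8, is read as the adduct of the C2 hydroxyl to an alkyne (C4a≡C8a) conjugated with a C4 ketone. One cycloisomerisation of the open-chain (S)-β-hydroxy ynone, which already carries the gem-diprenyl carbon C8, the C7 ester and the C2 stereocentre, closes ring C as a dihydropyranone without disturbing C2. The C4 ketone is then reduced cis to the phenyl group. The nucleophilic C4a of the resulting enol ether captures a C5–C6 ketene acetal unit hung on C7, closing ring A with the methoxy group fixed at C5.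

Key step: step 8

Remark: flavan numbering (O1, C2, C3, C4, C4a, C5–C8, C8a) is applied to every intermediate; the target SMILES decodes as (2S,4S) with phenyl and hydroxyl cis, and the hydroxy ester is assumed to be bought as the single S enantiomer.

Step 1
Reactants: 1 dimethyl malonate; 2 prenyl bromide (1-bromo-3-methylbut-2-ene)
Product: 4 dimethyl 2,2-bis(3-methylbut-2-enyl)malonate, via dimethyl 2-(3-methylbut-2-enyl)malonate 3 (not isolated)
Conditions: NaH (2.4 equiv), 2 (2.3 equiv), THF–DMF, 0 °C to rt
Reagents that add atoms: none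
Why: Malonic ester alkylation, in which the sodium enolate displaces the primary allylic bromide by SN2 twice in one flask, and excess base and halide should drive monoalkylated 3 on to the quaternary diester.

Step 2
Reactants: 4 dimethyl 2,2-bis(3-methylbut-2-enyl)malonate
Product: 5 methyl 2-formyl-5-methyl-2-(3-methylbut-2-enyl)hex-4-enoate
Conditions: iBu2AlH (1.1 equiv), CH2Cl2, −78 °C
Reagents that add atoms: none
Why: Partial ester reduction, in which the aluminium hemiacetal, held by chelation to the second ester carbonyl, should persist at −78 °C until work-up, so only one of the two equivalent esters reaches the aldehyde, and no stereocentre arises because the two prenyl groups are identical.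

Step 3
Reactants: 5 methyl 2-formyl-5-methyl-2-(3-methylbut-2-enyl)hex-4-enoate
Product: 6 methyl 2-ethynyl-5-methyl-2-(3-methylbut-2-enyl)hex-4-enoate
Conditions: Me3SiCHN2, LiN(iPr)2, THF, −78 °C to rt
Reagents that add atoms: (trimethylsilyl)diazomethane C[Si](C)(C)C=[N+]=[N-]
Why: Colvin rearrangement, in which lithiated Me3SiCHN2 adds to the non-enolisable aldehyde, loss of Me3SiOLi and N2 gives an alkylidene carbene whose fast 1,2-hydride shift delivers the terminal alkyne, and the cold aprotic medium avoids the retro-Claisen deformylation that methoxide could cause in an α-formyl ester.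

Step 4
Reactants: 7 ethyl (S)-3-hydroxy-3-phenylpropanoate
Product: 8 (3S)-3-hydroxy-N-methoxy-N-methyl-3-phenylpropanamide
Conditions: MeNH(OMe)·HCl (1.6 equiv), iPrMgCl (4.2 equiv), THF, −20 to 0 °C
Reagents that add atoms: N,O-dimethylhydroxylamine hydrochloride CNOC.Cl
Why: Ester aminolysis by the chloromagnesium amide gives the Weinreb amide while the hydroxyl sits as its magnesium alkoxide, which disfavours β-elimination and leaves the benzylic C–O bond, and hence the S configuration, untouched.

Step 5
Reactants: 8 (3S)-3-hydroxy-N-methoxy-N-methyl-3-phenylpropanamide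
Product: 9 (3S)-N-methoxy-N-methyl-3-phenyl-3-(triethylsilyloxy)propanamide
Conditions: Et3SiCl, imidazole, CH2Cl2, 0 °C to rt
Reagents that add atoms: chlorotriethylsilane CC[Si](Cl)(CC)CC
Why: Imidazole-promoted silylation masks the acidic hydroxyl for the acetylide step with a group labile enough to be removed later without base.

Step 6
Reactants: 6 methyl 2-ethynyl-5-methyl-2-(3-methylbut-2-enyl)hex-4-enoate; 9 (3S)-N-methoxy-N-methyl-3-phenyl-3-(triethylsilyloxy)propanamide
Product: 11 methyl (7S)-2,2-bis(3-methylbut-2-enyl)-5-oxo-7-phenyl-7-(triethylsilyloxy)hept-3-ynoate, via lithium acetylide 10 (not isolated)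
Conditions: 6, LiN(iPr)2 (1.05 equiv), THF, −78 °C; then 9, −78 to −10 °C; AcOH quench at −78 °C
Reagents that add atoms: lithium diisopropylamide CC(C)[N-]C(C)C.[Li+] (lithium of 10)
Why: Weinreb ketone synthesis, in which the amide base removes only the alkyne proton (the ester has no α-hydrogen and is shielded by the quaternary carbon), the acetylide adds once to give a chelated tetrahedral adduct, and the cold acidic quench releases the ynone with the liberated amines protonated so that they cannot add to it.

Step 7
Reactants: 11 methyl (7S)-2,2-bis(3-methylbut-2-enyl)-5-oxo-7-phenyl-7-(triethylsilyloxy)hept-3-ynoate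
Product: 12 methyl (7S)-7-hydroxy-2,2-bis(3-methylbut-2-enyl)-5-oxo-7-phenylhept-3-ynoate
Conditions: HF·pyridine, pyridine, THF, 0 °C
Reagents that add atoms: none
Why: Fluoride-mediated desilylation under buffered, weakly acidic conditions removes the triethylsilyl group without the base that would provoke retro-aldol cleavage or dehydration of the β-hydroxy ynone.

Step 8
Reactants: 12 methyl (7S)-7-hydroxy-2,2-bis(3-methylbut-2-enyl)-5-oxo-7-phenylhept-3-ynoate
Product: 13 methyl 5-methyl-2-(3-methylbut-2-enyl)-2-[(2S)-4-oxo-2-phenyl-2,3-dihydropyran-6-yl]hex-4-enoate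
Conditions: Ph3PAuNTf2 (5 mol %), CH2Cl2, 0 °C to rt
Reagents that add atoms: none
Why: The cationic monovalent gold centre binds the alkyne, the C2 hydroxyl adds to C8a anti to the metal, and the proton set free cleaves the C4a–Au bond of the vinylgold species, which gives 13 and returns the catalyst. The closest known reaction type is the π-acid-catalysed cycloisomerisation (intramolecular oxa-Michael addition) of β-hydroxy ynones to 2,3-dihydro-4H-pyran-4-ones. The one ring closes in the 6-endo-dig mode, because the ketone makes only C8a electrophilic, whereas a 5-exo closure would have to hit C4a, the electron-rich α-carbon. No stereocentre is created, and C2 stays S since its C–O bond is never broken and the neutral aprotic medium allows neither retro-aldol cleavage of 12 nor the enolate-triggered ring opening that racemises such pyranones in base. The step needs oxygen to win over the two prenyl alkenes (a 1,5-enyne array) and the ester carbonyl: both could form a five-membered ring only by attacking C4a, against the ynone polarisation, while attack on C8a would give a four-membered ring, so the substrate itself steers the catalyst to the hydroxyl. Because an sp carbon is open from all sides, the neighbouring quaternary C8 should not slow the attack.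

Step 9
Reactants: 13 methyl 5-methyl-2-(3-methylbut-2-enyl)-2-[(2S)-4-oxo-2-phenyl-2,3-dihydropyran-6-yl]hex-4-enoate
Product: 14 methyl 2-[(2S,4S)-4-hydroxy-2-phenyl-3,4-dihydro-2H-pyran-6-yl]-5-methyl-2-(3-methylbut-2-enyl)hex-4-enoate
Conditions: NaBH4, CeCl3·7H2O, MeOH, −78 °C
Reagents that add atoms: none
Why: Luche reduction, in which hydride adds 1,2 along the axial trajectory of the half-chair that keeps the C2 phenyl equatorial, so the new C4 hydroxyl should come out pseudo-equatorial and cis to phenyl (4S, substrate control by C2), the hindered ester is left alone, and the base-induced ring opening that threatens C2 is switched off.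

Step 10
Reactants: 14 methyl 2-[(2S,4S)-4-hydroxy-2-phenyl-3,4-dihydro-2H-pyran-6-yl]-5-methyl-2-(3-methylbut-2-enyl)hex-4-enoate
Product: 15 methyl 2-[(2S,4S)-4-(tert-butyldimethylsilyloxy)-2-phenyl-3,4-dihydro-2H-pyran-6-yl]-5-methyl-2-(3-methylbut-2-enyl)hex-4-enoate
Conditions: tBuMe2SiCl, imidazole, DMF, rt
Reagents that add atoms: tert-butylchlorodimethylsilane CC(C)(C)[Si](C)(C)Cl
Why: Imidazole-promoted silylation under non-acidic conditions turns the ionisable allylic alcohol into a bulky, weakly Lewis-basic ether that is a poor leaving group.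

Step 11
Reactants: 15 methyl 2-[(2S,4S)-4-(tert-butyldimethylsilyloxy)-2-phenyl-3,4-dihydro-2H-pyran-6-yl]-5-methyl-2-(3-methylbut-2-enyl)hex-4-enoate
Product: 17 2-[(2S,4S)-4-(tert-butyldimethylsilyloxy)-2-phenyl-3,4-dihydro-2H-pyran-6-yl]-5-methyl-2-(3-methylbut-2-enyl)hex-4-enoic acid, via potassium carboxylate 16 (not isolated)
Conditions: KOSiMe3 (3 equiv), THF, 50 °C; then cold dilute aq. AcOH; 17 used at once
Reagents that add atoms: potassium trimethylsilanolate C[Si](C)(C)[O-].[K+]
Why: Anhydrous silanolate cleavage of a methyl ester copes with a hindered carbonyl because the methyl carbon can be attacked as well, the enol ether, silyl ether and alkenes are inert to base, nothing is epimerisable, and a cold weak acid frees the acid without protonating C4a.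

Step 12
Reactants: 17 2-[(2S,4S)-4-(tert-butyldimethylsilyloxy)-2-phenyl-3,4-dihydro-2H-pyran-6-yl]-5-methyl-2-(3-methylbut-2-enyl)hex-4-enoic acid; 18 1,1-dimethoxyethene
Product: 20 4-[(2S,4S)-4-(tert-butyldimethylsilyloxy)-2-phenyl-3,4-dihydro-2H-pyran-6-yl]-1,1-dimethoxy-7-methyl-4-(3-methylbut-2-enyl)octa-1,6-dien-3-one, via acid chloride 19 (not isolated)
Conditions: Me2C=C(Cl)NMe2 (1.2 equiv), CH2Cl2, 0 °C; then 18 (4 equiv), Et3N (2 equiv), 0 to 35 °C; crude 20 filtered through basic alumina
Reagents that add atoms: 1-chloro-N,N,2-trimethylprop-1-en-1-amine CC(C)=C(Cl)N(C)C (chlorine of 19)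
Why: The α-chloroenamine makes the acid chloride under neutral conditions without free HCl, and the known C-acylation of ketene acetals by acid chlorides then joins C7 to the nucleophilic CH2 of 18, with Et3N deprotonating the dimethoxycarbenium intermediate before chloride can demethylate it and with no ketene pathway open because 19 has no α-hydrogen.

Step 13
Reactants: 20 4-[(2S,4S)-4-(tert-butyldimethylsilyloxy)-2-phenyl-3,4-dihydro-2H-pyran-6-yl]-1,1-dimethoxy-7-methyl-4-(3-methylbut-2-enyl)octa-1,6-dien-3-one
Product: 21 (2S,4S)-4-(tert-butyldimethylsilyloxy)-5-methoxy-8,8-bis(3-methylbut-2-enyl)-2-phenyl-3,4-dihydro-2H-chromen-7(8H)-one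
Conditions: Me3SiOTf (1.1 equiv), 2,6-di-tert-butyl-4-methylpyridine (1.5 equiv), CH2Cl2, −78 to −30 °C
Reagents that add atoms: none
Why: Proposed new method: Me3SiOTf should silylate the most Lewis-basic site, the C7 carbonyl of the push–pull ketene acetal, to give a 1,1-dimethoxy-3-silyloxyallyl cation whose C5 end is held next to C4a by the gem-diprenyl carbon; C4a, the nucleophilic β-carbon of the ring C enol ether, attacks C5 (6-endo-trig), the hindered pyridine removes the C4a proton (the only one available, C8 being quaternary) to restore C4a=C8a, and loss of Me3SiOMe from the C5 ketal gives the 5-methoxy dienone, so the oxygen pattern of ring A is fixed by connectivity. The closest known reaction types are the Lewis-acid addition of enol ethers to orthoesters, the Mukaiyama–Michael addition–elimination on β-alkoxy enones and the Vilsmeier–Haack C-formylation of glycals, the last of which shows that a stabilised carbenium ion can substitute this position without Ferrier loss of the allylic oxygen; low temperature, the absence of free acid and the bulky silyl ether serve the same end, the prenyl alkenes are much weaker π-nucleophiles than the enol ether, and neither C2 nor C4 is touched.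

Step 14
Reactants: 21 (2S,4S)-4-(tert-butyldimethylsilyloxy)-5-methoxy-8,8-bis(3-methylbut-2-enyl)-2-phenyl-3,4-dihydro-2H-chromen-7(8H)-one
Product: 22 pongaflavanol, (2S,4S)-4-hydroxy-5-methoxy-8,8-bis(3-methylbut-2-enyl)-2-phenyl-3,4-dihydro-2H-chromen-7(8H)-one
Conditions: Bu4NF, AcOH (1:1), THF, 0 °C to rt
Reagents that add atoms: none
Why: Fluoride-mediated desilylation buffered with AcOH frees the C4 hydroxyl without acid that could ionise it or strong base, and neither stereocentre takes part.

Compound list
1 | dimethyl malonate | COC(=O)CC(=O)OC | starting material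
2 | prenyl bromide (1-bromo-3-methylbut-2-ene) | CC(C)=CCBr | starting material
3 | dimethyl 2-(3-methylbut-2-enyl)malonate | COC(=O)C(CC=C(C)C)C(=O)OC | intermediate
4 | dimethyl 2,2-bis(3-methylbut-2-enyl)malonate | COC(=O)C(CC=C(C)C)(CC=C(C)C)C(=O)OC | intermediate
5 | methyl 2-formyl-5-methyl-2-(3-methylbut-2-enyl)hex-4-enoate | COC(=O)C(CC=C(C)C)(CC=C(C)C)C=O | intermediate
6 | methyl 2-ethynyl-5-methyl-2-(3-methylbut-2-enyl)hex-4-enoate | COC(=O)C(CC=C(C)C)(CC=C(C)C)C#C | intermediate
7 | ethyl (S)-3-hydroxy-3-phenylpropanoate | CCOC(=O)C[C@H](O)c1ccccc1 | starting material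
8 | (3S)-3-hydroxy-N-methoxy-N-methyl-3-phenylpropanamide | CON(C)C(=O)C[C@H](O)c1ccccc1 | intermediate
9 | (3S)-N-methoxy-N-methyl-3-phenyl-3-(triethylsilyloxy)propanamide | CON(C)C(=O)C[C@H](O[Si](CC)(CC)CC)c1ccccc1 | intermediate
10 | lithium acetylide of 6, methyl 2-(lithioethynyl)-5-methyl-2-(3-methylbut-2-enyl)hex-4-enoate | COC(=O)C(CC=C(C)C)(CC=C(C)C)C#C[Li] | intermediate
11 | methyl (7S)-2,2-bis(3-methylbut-2-enyl)-5-oxo-7-phenyl-7-(triethylsilyloxy)hept-3-ynoate | COC(=O)C(CC=C(C)C)(CC=C(C)C)C#CC(=O)C[C@H](O[Si](CC)(CC)CC)c1ccccc1 | intermediate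
12 | methyl (7S)-7-hydroxy-2,2-bis(3-methylbut-2-enyl)-5-oxo-7-phenylhept-3-ynoate | COC(=O)C(CC=C(C)C)(CC=C(C)C)C#CC(=O)C[C@H](O)c1ccccc1 | intermediate
13 | methyl 5-methyl-2-(3-methylbut-2-enyl)-2-[(2S)-4-oxo-2-phenyl-2,3-dihydropyran-6-yl]hex-4-enoate | COC(=O)C(CC=C(C)C)(CC=C(C)C)C1=CC(=O)C[C@@H](c2ccccc2)O1 | intermediate
14 | methyl 2-[(2S,4S)-4-hydroxy-2-phenyl-3,4-dihydro-2H-pyran-6-yl]-5-methyl-2-(3-methylbut-2-enyl)hex-4-enoate | COC(=O)C(CC=C(C)C)(CC=C(C)C)C1=C[C@@H](O)C[C@@H](c2ccccc2)O1 | intermediate
15 | methyl 2-[(2S,4S)-4-(tert-butyldimethylsilyloxy)-2-phenyl-3,4-dihydro-2H-pyran-6-yl]-5-methyl-2-(3-methylbut-2-enyl)hex-4-enoate | COC(=O)C(CC=C(C)C)(CC=C(C)C)C1=C[C@@H](O[Si](C)(C)C(C)(C)C)C[C@@H](c2ccccc2)O1 | intermediate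
16 | potassium carboxylate of 17 | [K+].[O-]C(=O)C(CC=C(C)C)(CC=C(C)C)C1=C[C@@H](O[Si](C)(C)C(C)(C)C)C[C@@H](c2ccccc2)O1 | intermediate
17 | 2-[(2S,4S)-4-(tert-butyldimethylsilyloxy)-2-phenyl-3,4-dihydro-2H-pyran-6-yl]-5-methyl-2-(3-methylbut-2-enyl)hex-4-enoic acid | OC(=O)C(CC=C(C)C)(CC=C(C)C)C1=C[C@@H](O[Si](C)(C)C(C)(C)C)C[C@@H](c2ccccc2)O1 | intermediate
18 | 1,1-dimethoxyethene | C=C(OC)OC | starting material
19 | acid chloride of 17 | ClC(=O)C(CC=C(C)C)(CC=C(C)C)C1=C[C@@H](O[Si](C)(C)C(C)(C)C)C[C@@H](c2ccccc2)O1 | intermediate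
20 | 4-[(2S,4S)-4-(tert-butyldimethylsilyloxy)-2-phenyl-3,4-dihydro-2H-pyran-6-yl]-1,1-dimethoxy-7-methyl-4-(3-methylbut-2-enyl)octa-1,6-dien-3-one | COC(OC)=CC(=O)C(CC=C(C)C)(CC=C(C)C)C1=C[C@@H](O[Si](C)(C)C(C)(C)C)C[C@@H](c2ccccc2)O1 | intermediate
21 | (2S,4S)-4-(tert-butyldimethylsilyloxy)-5-methoxy-8,8-bis(3-methylbut-2-enyl)-2-phenyl-3,4-dihydro-2H-chromen-7(8H)-one | COC1=CC(=O)C(CC=C(C)C)(CC=C(C)C)C2=C1[C@@H](O[Si](C)(C)C(C)(C)C)C[C@@H](c1ccccc1)O2 | intermediate
22 | pongaflavanol, (2S,4S)-4-hydroxy-5-methoxy-8,8-bis(3-methylbut-2-enyl)-2-phenyl-3,4-dihydro-2H-chromen-7(8H)-one | COC1=CC(=O)C(CC=C(C)C)(CC=C(C)C)C2=C1[C@@H](O)C[C@@H](c1ccccc1)O2 | target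

Total step count: 14. Longest linear sequence: 12 steps (steps 1–3, then 6–14); steps 4 and 5 form the short branch.

Steps most likely to fail

Step 13.
- **What may go wrong:** Lewis-acid ionisation of the allylic C4 silyloxy group (Ferrier-type), with loss or scrambling of C4, may outrun C–C bond formation. The strongly stabilised cation may also simply not be attacked.
- **Fallback:** a base-mediated ring closure that uses known chemistry only; it sets out from acid 17 and comes back at 21.
- **Course:** MeLi (2.2 equiv, Et2O, 0 °C) should add to the lithium carboxylate and give the C7 methyl ketone F1. Cl3CCOCl and pyridine in CH2Cl2 should acylate the enol ether at C4a without any Lewis acid (β-trichloroacetylation of enol ethers) and give the C4a trichloroacetyl ketone F2. NaOMe in MeOH should convert this by haloform-type cleavage into the C4a methyl ester F3. On warming, Dieckmann condensation of the C6 enolate on the C5 ester should close ring A to the enolised 5-hydroxy dienone F4. O-methylation with Me3SiCHN2 in toluene–MeOH should then give 21.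
- **Price:** methylation may also take place at the C7 oxygen, so a separation of two enol ethers has to be accepted.

Step 12.
- **What may go wrong:** acylation at the neopentyl-like carbonyl may be slow. Chloride may demethylate the dimethoxycarbenium intermediate, which leads to the β-keto ester level. Acid 17 may be protonated at C4a with loss of CO2 before it is activated.
- **Fallback:** the C7–C6 bond is built from the other side, with no acid chloride needed; it sets out from 17 and comes back at 20.
- **Course:** The C7 methyl ketone F1, made with MeLi as above, is deprotonated with LiN(SiMe3)2 in THF and treated with CS2 and then MeI (2 equiv) to give the α-oxo ketene dithioacetal F5. Two addition–elimination exchanges with NaOMe in refluxing MeOH should replace both methylthio groups and give 20. All of this runs under basic conditions, which the enol ether and the silyl ether tolerate.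

Step 8.
- **What may go wrong:** the catalyst may be diverted by the prenyl alkenes into enyne cycloisomerisation, or be held by them so that turnover stalls.
- **Fallback:** an amine relay in place of π-acid catalysis; it sets out from 12 and comes back at 13.
- **Course:** Et2NH in EtOH at rt should add to C8a of the ynone and give the enaminone F6. Brief treatment with AcOH in toluene should let the C2 hydroxyl displace the amine by addition–elimination through the iminium form, which closes the same O1–C8a bond and gives 13 with C2 unchanged.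

Further compounds
F1 | step 13 | 3-[(2S,4S)-4-(tert-butyldimethylsilyloxy)-2-phenyl-3,4-dihydro-2H-pyran-6-yl]-6-methyl-3-(3-methylbut-2-enyl)hept-5-en-2-one | CC(=O)C(CC=C(C)C)(CC=C(C)C)C1=C[C@@H](O[Si](C)(C)C(C)(C)C)C[C@@H](c2ccccc2)O1
F2 | step 13 | 3-[(2S,4S)-4-(tert-butyldimethylsilyloxy)-2-phenyl-5-(trichloroacetyl)-3,4-dihydro-2H-pyran-6-yl]-6-methyl-3-(3-methylbut-2-enyl)hept-5-en-2-one | CC(=O)C(CC=C(C)C)(CC=C(C)C)C1=C(C(=O)C(Cl)(Cl)Cl)[C@@H](O[Si](C)(C)C(C)(C)C)C[C@@H](c2ccccc2)O1
F3 | step 13 | methyl (2S,4S)-4-(tert-butyldimethylsilyloxy)-6-[6-methyl-3-(3-methylbut-2-enyl)-2-oxohept-5-en-3-yl]-2-phenyl-3,4-dihydro-2H-pyran-5-carboxylate | CC(=O)C(CC=C(C)C)(CC=C(C)C)C1=C(C(=O)OC)[C@@H](O[Si](C)(C)C(C)(C)C)C[C@@H](c2ccccc2)O1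
F4 | step 13 | (2S,4S)-4-(tert-butyldimethylsilyloxy)-5-hydroxy-8,8-bis(3-methylbut-2-enyl)-2-phenyl-3,4-dihydro-2H-chromen-7(8H)-one | OC1=CC(=O)C(CC=C(C)C)(CC=C(C)C)C2=C1[C@@H](O[Si](C)(C)C(C)(C)C)C[C@@H](c1ccccc1)O2
F5 | step 12 | 4-[(2S,4S)-4-(tert-butyldimethylsilyloxy)-2-phenyl-3,4-dihydro-2H-pyran-6-yl]-7-methyl-4-(3-methylbut-2-enyl)-1,1-bis(methylsulfanyl)octa-1,6-dien-3-one | CSC(SC)=CC(=O)C(CC=C(C)C)(CC=C(C)C)C1=C[C@@H](O[Si](C)(C)C(C)(C)C)C[C@@H](c2ccccc2)O1
F6 | step 8 | methyl (3E,7S)-3-(diethylamino)-7-hydroxy-2,2-bis(3-methylbut-2-enyl)-5-oxo-7-phenylhept-3-enoate | COC(=O)C(CC=C(C)C)(CC=C(C)C)/C(N(CC)CC)=C\C(=O)C[C@H](O)c1ccccc1
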